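Partner is the easy thing to count: charged in the smaller amount in the south-west run, it is that run's limiting reagent, and substrate there stops falling at 48%.

| flask | substrate | partner | capture agent | remark | time |
|---|---|---|---|---|---|
| south-west | 29 mM | 19 mM | 29 mM | run made earlier |  |
| north-east | 29 mM | 98 mM | 29 mM | run made earlier |  |
| ash | 29 mM | 29.0 mM | 29.0 mM |  | 10 h |
| oak | 29 mM | 14.5 mM | 29.0 mM |  | 10 h |
| alder | 29 mM | 72.5 mM | 29.0 mM |  | 10 h |

| run | time / h | double product / % | tetra adduct / % | substrate / % |
|---|---|---|---|---|
| south-west | 0.833 | 3 | 0 | 46 |
| south-west | 1.50 | 4 | 0 | 50 |
| south-west | 3.00 | 2 | 2 | 49 |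
| south-west | 5.00 | 0 | 1 | 48 |
| south-west | 10.0 | 0 | 1 | 48 |
| north-east | 2.00 | 2 | 37 | 0 |
| north-east | 4.00 | 0 | 34 | 0 |
| north-east | 6.00 | 1 | 29 | 0 |
| north-east | 8.00 | 0 | 30 | 2 |
| north-east | 10.0 | 0 | 33 | 0 |

(scatter of a reading: 1.5 percentage points)

- which of these holds the largest part of the substrate at the end of ash (tetra adduct / tris adduct / double product / substrate / single product)
- which of these holds the largest part of the substrate at the end of oak (tetra adduct / tris adduct / double product / substrate / single product)
- which of these holds the largest part of the substrate at the end of alder (tetra adduct / tris adduct / double product / substrate / single product)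
- how much double product is there at the end of alder, in percent of the substrate charged

Write the balance of partner. Every substrate taken uses one partner, and every further addition to a product uses another. That gives the partner cost, the partner spent per substrate taken, 1.26 in south-west. North-east is counted the same way, on the assumption that partner is spent there too.

| run | partner per substrate charged | substrate taken | partner cost |
|---|---|---|---|
| south-west | 0.655 | 52.0% | 1.26 |
| north-east | 3.38 | 100% | 3.38 |

Reading the first row, the south-west cost lies nearer one addition than two. Held for ash, it leaves 20.6% substrate, and single product should lead. Held for oak, it leaves 60.3% substrate, which is more than the part taken, so substrate should lead.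

The second row shows substrate gone, and alder should follow it. Its cost then equals its charge, 2.50, between 2 and 3. Double product reads 0% and 0% at the end of the two runs, against a scatter of 1.5 percentage points, so it is not expected to carry that mean, and tris adduct should lead alder.

The forecast names single product, substrate and tris adduct in turn, with 1% double product in alder: “Double product is only a transient, drained by capture agent.”

    double product + capture agent → trapped intermediate (k = 0.319 M⁻¹ min⁻¹)
    substrate + partner → single product + by-product (k = 5.38 M⁻¹ min⁻¹)
    partner + double product → tris adduct + by-product (k = 9.66 M⁻¹ min⁻¹)
    partner + single product → double product + by-product (k = 2.94 M⁻¹ min⁻¹)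
    partner + tris adduct → tetra adduct + by-product (k = 1.06 M⁻¹ min⁻¹)
    partner + tetra adduct → over-reaction product (k = 0.210 M⁻¹ min⁻¹)
    tetra adduct ⇌ isomer of the product (K = 0.404, k = 0.00192 min⁻¹)

Alder ends at 0.0818% double product, and tris adduct leads at 45.6%; single product leads ash at 47.9% and substrate leads oak at 57.9%. With the capture step struck out, alder's double product stands at 9.35%. Trapped intermediate, which is not among the species asked about, holds 12.0% of alder, yet the partner cost needs no such name: alder's is 2.56. The flask with alder's partner but 120 mM of substrate has a charge of 0.604, so 1.26 gives 52.0% substrate left, and that flask holds 51%.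

All runs are calculated for an exercise.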